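**Plan**

- Retrosynthesis: the three free hydroxyls (O3, O5, O4') are masked as silyl ethers and the O7–prenyl bond is cut last. The C3–O bond is cut back to the flavone. Ring C is cut at C4–C4a (Friedel–Crafts acylation) and O1–C2 (oxa-Michael addition), which separates a ring B arylpropiolate (from vanillin) from a ring A phenol.
- Ring A is cut to open-chain pieces at C4a–C8a, C5–C6 and C8–C8a: a diazo enone (C6, C7, C8, C8a with the 7-O-benzyl and 8-OMe groups) and triisopropylsilyloxyethyne (C4a, C5).
- Enabling feature: in ring A, O1 (on C8a) and the C5 oxygen are meta to each other across C4a–H, with C8–OMe and C7–O on the other flank and C6–H between C5 and C7. A vinylketene carbonyl (giving C8a–O1) and a silyl ynol ether (giving C5–O) deliver this pattern with every oxygen already differentiated.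
- Forward order: ring B is bought, ring A is formed first (benzannulation), ring C second (oxa-Michael, then acylation at C4a). C3 hydroxylation, exchange of benzyl for prenyl at O7 and global desilylation follow.
- Stereochemistry: the target has no stereocentre and no stereogenic double bond. The enol ether geometries of intermediates are lost in the electrocyclisations and in the acid-mediated ring closure.

Key step: step 5

Remark on the chemistry: diazomethane (in ether) and dimethyldioxirane (in acetone) are taken as separately prepared stock solutions.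

**Route**

Step 1
Reactants: 1 methyl 2-(benzyloxy)acetate; 2 methyl formate
Product: 4 methyl (Z)-2-(benzyloxy)-3-methoxyprop-2-enoate, via sodium formyl enolate 3 (not isolated)
Conditions: NaH, HCO2Me (excess), THF, 0 °C → rt; then Me2SO4, DMF, rt
Reagents that add atoms: dimethyl sulfate, COS(=O)(=O)OC
Why: Crossed Claisen formylation of the alkoxyacetate by the non-enolisable formate gives the stabilised formyl enolate, which dimethyl sulfate in DMF should methylate on oxygen (the standard β-methoxyacrylate synthesis), the isomer with OMe anti to the ester being favoured and the geometry being irrelevant after step 5.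

Step 2
Reactants: 4 methyl (Z)-2-(benzyloxy)-3-methoxyprop-2-enoate
Product: 5 (Z)-2-(benzyloxy)-3-methoxyprop-2-enoic acid
Conditions: LiOH·H2O, THF/H2O (3:1), rt; then 1 M HCl, 0 °C, pH 3
Reagents that add atoms: lithium hydroxide, [Li+].[OH-]
Why: Ordinary ester saponification, in which the push–pull enol ether should tolerate hydroxide and a brief cold acidification as other β-methoxyacrylates do.

Step 3
Reactants: 5 (Z)-2-(benzyloxy)-3-methoxyprop-2-enoic acid
Product: 7 (Z)-3-(benzyloxy)-1-diazo-4-methoxybut-3-en-2-one, via acid chloride 6 (not isolated)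
Conditions: Me2C=C(Cl)NMe2 (1.1 equiv), CH2Cl2, 0 °C → rt; then CH2N2 (3 equiv), Et2O, 0 °C, dark
Reagents that add atoms: diazomethane, C=[N+]=[N-]
Why: The Ghosez chloroenamine forms the acid chloride without free HCl, and acylation of excess diazomethane (first stage of the Arndt–Eistert sequence) should give the diazo ketone, the donor-substituted trisubstituted alkene being too electron-rich for dipolar cycloaddition with diazomethane.

Step 4
Reactants: 8 3-phenylisoxazole; 9 triisopropylsilyl chloride
Product: 12 triisopropylsilyloxyethyne, via 5-lithio-3-phenylisoxazole 10 (not isolated), via lithium ethynolate 11 (not isolated)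
Conditions: n-BuLi (1.0 equiv), THF, −78 → −40 °C; then TIPSCl, −78 → 0 °C
Reagents that add atoms: none
Why: Lithiation at C5 of a 3-substituted isoxazole triggers cycloreversion to benzonitrile and lithium ethynolate, and bulky trialkylsilyl chlorides are known to silylate ynolates on oxygen (O-silylation of ynolates), which should give the silyl ynol ether.

Step 5
Reactants: 7 (Z)-3-(benzyloxy)-1-diazo-4-methoxybut-3-en-2-one; 12 triisopropylsilyloxyethyne
Product: 17 3-(benzyloxy)-2-methoxy-5-(triisopropylsilyloxy)phenol, via vinylketene 13 (not isolated), via vinylcyclobutenone 14 (not isolated), via dienylketene 15 (not isolated), via cyclohexadienone 16 (not isolated)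
Conditions: hν (300 nm, Pyrex), 12 (1.5 equiv), ClCH2CH2Cl (degassed), rt; then 80 °C
Reagents that add atoms: none
Why: Irradiation expels N2 from 7 and the Wolff shift of the alkenyl group gives vinylketene 13, whose electrophilic carbonyl carbon is attacked by the nucleophilic CH terminus of ynol ether 12 in a regiospecific (2+2) cycloaddition to 4-vinylcyclobutenone 14. Four-electron electrocyclic opening of 14 gives dienylketene 15, and six-electron electrocyclic closure between the ketene carbon and the methoxy-bearing terminus forms ring A as cyclohexadienone 16, which tautomerises to phenol 17. This is the Danheiser benzannulation in its photochemical Wolff variant, known for α,β-unsaturated α'-diazo ketones with trialkylsilyloxyalkynes. The six-membered ring therefore closes by a 6π electrocyclisation that makes C8–C8a after the cycloaddition has made C4a–C8a and C5–C6; no stereocentre is created and both enol ether geometries converge. The selectivity needed is regiochemical and is secured by the polarity match of ketene and ynol ether, which joins the silyloxy carbon to the former diazo carbon and so places OSi meta, H ortho and OMe ortho to the new hydroxyl. The long-wavelength lamp and the aprotic medium are chosen to keep the benzyl ether and the silyl ynol ether intact.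

Step 6
Reactants: 18 vanillin (4-hydroxy-3-methoxybenzaldehyde); 9 triisopropylsilyl chloride
Product: 19 3-methoxy-4-(triisopropylsilyloxy)benzaldehyde
Conditions: imidazole, DMF, rt
Reagents that add atoms: none
Why: Standard silylation of a phenol with a silyl chloride and imidazole; the triisopropylsilyl ether is chosen because it should survive organolithium, acid, oxidant and hydrogenation and leave with fluoride at the end.

Step 7
Reactants: 19 3-methoxy-4-(triisopropylsilyloxy)benzaldehyde
Product: 20 4-(2,2-dibromoethenyl)-2-methoxy-1-(triisopropylsilyloxy)benzene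
Conditions: CBr4, PPh3, CH2Cl2, 0 °C
Reagents that add atoms: carbon tetrabromide, BrC(Br)(Br)Br
Why: Corey–Fuchs (Ramirez) dibromomethylenation of the aldehyde by the ylide formed from CBr4 and PPh3.

Step 8
Reactants: 20 4-(2,2-dibromoethenyl)-2-methoxy-1-(triisopropylsilyloxy)benzene
Product: 22 allyl 3-[3-methoxy-4-(triisopropylsilyloxy)phenyl]prop-2-ynoate, via lithium arylethynide 21 (not isolated)
Conditions: n-BuLi (2.1 equiv), THF, −78 → 0 °C; then ClCO2CH2CH=CH2, −78 °C → rt
Reagents that add atoms: allyl chloroformate, C=CCOC(=O)Cl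
Why: Second stage of the Corey–Fuchs sequence: bromine–lithium exchange, Fritsch–Buttenberg–Wiechell 1,2-shift and deprotonation give the lithium acetylide, which the chloroformate should acylate at low temperature.

Step 9
Reactants: 17 3-(benzyloxy)-2-methoxy-5-(triisopropylsilyloxy)phenol; 22 allyl 3-[3-methoxy-4-(triisopropylsilyloxy)phenyl]prop-2-ynoate
Product: 23 allyl (Z)-3-[3-(benzyloxy)-2-methoxy-5-(triisopropylsilyloxy)phenoxy]-3-[3-methoxy-4-(triisopropylsilyloxy)phenyl]prop-2-enoate
Conditions: Cs2CO3 (0.2 equiv), DMF, 4 Å MS, 60 °C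
Reagents that add atoms: none
Why: Base-catalysed oxa-Michael addition of the phenoxide to the β-carbon of the arylpropiolate, with anti protonation expected to favour the Z enol ether (ester cis to aryloxy), run with substoichiometric carbonate under anhydrous conditions to spare the silyl ethers.

Step 10
Reactants: 23 allyl (Z)-3-aryloxy-3-arylprop-2-enoate (as named in step 9)
Product: 24 (Z)-3-[3-(benzyloxy)-2-methoxy-5-(triisopropylsilyloxy)phenoxy]-3-[3-methoxy-4-(triisopropylsilyloxy)phenyl]prop-2-enoic acid
Conditions: Pd(PPh3)4 (5 mol %), morpholine, THF, rt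
Reagents that add atoms: none
Why: Tsuji–Trost deallylation, in which zerovalent palladium ionises the allyl ester and morpholine captures the allyl fragment, frees the acid under neutral conditions that spare the aryl silyl ethers, which aqueous hydroxide would endanger.

Step 11
Reactants: 24 (Z)-3-aryloxy-3-arylprop-2-enoic acid (as named in step 10)
Product: 26 7-(benzyloxy)-8-methoxy-2-[3-methoxy-4-(triisopropylsilyloxy)phenyl]-5-(triisopropylsilyloxy)-4H-chromen-4-one, via mixed trifluoroacetic anhydride 25 (not isolated)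
Conditions: (CF3CO)2O, CH2Cl2, 0 °C → rt
Reagents that add atoms: none
Why: Intramolecular Friedel–Crafts acylation through the mixed anhydride: C4a is the only free ring A carbon ortho to the enol ether oxygen and is activated by three ortho/para oxygens, so ring C should close as the six-membered 4-pyranone while the acidic medium equilibrates the alkene geometry.

Step 12
Reactants: 26 7-(benzyloxy)-8-methoxy-2-[3-methoxy-4-(triisopropylsilyloxy)phenyl]-5-(triisopropylsilyloxy)-4H-chromen-4-one
Product: 28 7-(benzyloxy)-3-hydroxy-8-methoxy-2-[3-methoxy-4-(triisopropylsilyloxy)phenyl]-5-(triisopropylsilyloxy)-4H-chromen-4-one, via flavone 2,3-epoxide 27 (not isolated)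
Conditions: dimethyldioxirane (acetone solution), CH2Cl2, 0 °C → rt; then p-TsOH (cat.), CHCl3, rt
Reagents that add atoms: dimethyldioxirane, CC1(C)OO1
Why: Dimethyldioxirane epoxidises the C2=C3 bond of flavones, and acid-catalysed opening of the epoxide at C2 with loss of the C3 proton gives the 3-hydroxyflavone, a known flavone-to-flavonol conversion that tolerates benzyl and silyl ethers.

Step 13
Reactants: 28 7-(benzyloxy)-3-hydroxy-8-methoxy-2-[3-methoxy-4-(triisopropylsilyloxy)phenyl]-5-(triisopropylsilyloxy)-4H-chromen-4-one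
Product: 29 7-(benzyloxy)-8-methoxy-2-[3-methoxy-4-(triisopropylsilyloxy)phenyl]-3,5-bis(triisopropylsilyloxy)-4H-chromen-4-one
Conditions: i-Pr3SiOTf, 2,6-lutidine, CH2Cl2, 0 °C
Reagents that add atoms: triisopropylsilyl trifluoromethanesulfonate, CC(C)[Si](OS(=O)(=O)C(F)(F)F)(C(C)C)C(C)C
Why: Silylation of the enolic 3-OH with a silyl triflate and a hindered pyridine base, so that only one hydroxyl is free in step 15 and all three silyl groups leave together in step 16.

Step 14
Reactants: 29 7-(benzyloxy)-8-methoxy-2-[3-methoxy-4-(triisopropylsilyloxy)phenyl]-3,5-bis(triisopropylsilyloxy)-4H-chromen-4-one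
Product: 30 7-hydroxy-8-methoxy-2-[3-methoxy-4-(triisopropylsilyloxy)phenyl]-3,5-bis(triisopropylsilyloxy)-4H-chromen-4-one
Conditions: H2 (1 atm), Pd/C (10%), EtOAc, rt
Reagents that add atoms: none
Why: Hydrogenolysis of the benzyl aryl ether over palladium on carbon, under which the silyl ethers and the fully substituted C2=C3 bond of the chromone should stay untouched.

Step 15
Reactants: 30 7-hydroxy-8-methoxy-2-[3-methoxy-4-(triisopropylsilyloxy)phenyl]-3,5-bis(triisopropylsilyloxy)-4H-chromen-4-one; 31 prenyl bromide (1-bromo-3-methylbut-2-ene)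
Product: 32 8-methoxy-2-[3-methoxy-4-(triisopropylsilyloxy)phenyl]-7-[(3-methylbut-2-en-1-yl)oxy]-3,5-bis(triisopropylsilyloxy)-4H-chromen-4-one
Conditions: K2CO3, acetone, rt
Reagents that add atoms: none
Why: Williamson etherification, in which the C7 phenoxide, the only free hydroxyl and para to the C4 carbonyl, displaces bromide from the primary allylic halide by SN2 at room temperature.

Step 16
Reactants: 32 8-methoxy-2-[3-methoxy-4-(triisopropylsilyloxy)phenyl]-7-[(3-methylbut-2-en-1-yl)oxy]-3,5-bis(triisopropylsilyloxy)-4H-chromen-4-one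
Product: 33 3,5-dihydroxy-2-(4-hydroxy-3-methoxyphenyl)-8-methoxy-7-[(3-methylbut-2-en-1-yl)oxy]-4H-chromen-4-one (CNP0210396.0)
Conditions: Bu4NF (3.5 equiv), AcOH (3.5 equiv), THF, 0 °C
Reagents that add atoms: none
Why: Fluoride cleaves the three Si–O bonds (two aryl ethers and one enol ether, all with good oxyanion leaving groups), and buffering with acetic acid keeps the medium near neutral so that the prenyl ether and the flavonol should survive.

**Compound list**

1 | methyl 2-(benzyloxy)acetate | COC(=O)COCc1ccccc1 | starting material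
2 | methyl formate | COC=O | starting material
3 | sodium salt of methyl 2-(benzyloxy)-3-oxopropanoate (formyl enolate, not isolated) | [Na+].O=C[C-](OCc1ccccc1)C(=O)OC | intermediate
4 | methyl (Z)-2-(benzyloxy)-3-methoxyprop-2-enoate | CO/C=C(\OCc1ccccc1)C(=O)OC | intermediate
5 | (Z)-2-(benzyloxy)-3-methoxyprop-2-enoic acid | CO/C=C(\OCc1ccccc1)C(=O)O | intermediate
6 | (Z)-2-(benzyloxy)-3-methoxyprop-2-enoyl chloride (not isolated) | CO/C=C(\OCc1ccccc1)C(=O)Cl | intermediate
7 | (Z)-3-(benzyloxy)-1-diazo-4-methoxybut-3-en-2-one | CO/C=C(\OCc1ccccc1)C(=O)C=[N+]=[N-] | intermediate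
8 | 3-phenylisoxazole | c1ccc(-c2ccon2)cc1 | starting material
9 | triisopropylsilyl chloride | CC(C)[Si](Cl)(C(C)C)C(C)C | starting material
10 | 5-lithio-3-phenylisoxazole (not isolated) | [Li]c1cc(-c2ccccc2)no1 | intermediate
11 | lithium ethynolate (not isolated) | [Li]OC#C | intermediate
12 | triisopropylsilyloxyethyne | C#CO[Si](C(C)C)(C(C)C)C(C)C | intermediate
13 | (Z)-3-(benzyloxy)-4-methoxybuta-1,3-dien-1-one (vinylketene, not isolated) | CO/C=C(\OCc1ccccc1)C=C=O | intermediate
14 | 4-[(Z)-1-(benzyloxy)-2-methoxyethenyl]-3-(triisopropylsilyloxy)cyclobut-2-en-1-one (racemic, not isolated) | O=C1C=C(O[Si](C(C)C)(C(C)C)C(C)C)C1/C(OCc1ccccc1)=C/OC | intermediate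
15 | (3E,5Z)-5-(benzyloxy)-6-methoxy-3-(triisopropylsilyloxy)hexa-1,3,5-trien-1-one (dienylketene, not isolated) | O=C=C/C(O[Si](C(C)C)(C(C)C)C(C)C)=C\C(OCc1ccccc1)=C\OC | intermediate
16 | 5-(benzyloxy)-6-methoxy-3-(triisopropylsilyloxy)cyclohexa-2,4-dien-1-one (racemic, not isolated) | O=C1C=C(O[Si](C(C)C)(C(C)C)C(C)C)C=C(OCc2ccccc2)C1OC | intermediate
17 | 3-(benzyloxy)-2-methoxy-5-(triisopropylsilyloxy)phenol | Oc1cc(O[Si](C(C)C)(C(C)C)C(C)C)cc(OCc2ccccc2)c1OC | intermediate
18 | vanillin (4-hydroxy-3-methoxybenzaldehyde) | COc1cc(C=O)ccc1O | starting material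
19 | 3-methoxy-4-(triisopropylsilyloxy)benzaldehyde | COc1cc(C=O)ccc1O[Si](C(C)C)(C(C)C)C(C)C | intermediate
20 | 4-(2,2-dibromoethenyl)-2-methoxy-1-(triisopropylsilyloxy)benzene | COc1cc(C=C(Br)Br)ccc1O[Si](C(C)C)(C(C)C)C(C)C | intermediate
21 | lithium [3-methoxy-4-(triisopropylsilyloxy)phenyl]ethynide (not isolated) | [Li]C#Cc1ccc(O[Si](C(C)C)(C(C)C)C(C)C)c(OC)c1 | intermediate
22 | allyl 3-[3-methoxy-4-(triisopropylsilyloxy)phenyl]prop-2-ynoate | C=CCOC(=O)C#Cc1ccc(O[Si](C(C)C)(C(C)C)C(C)C)c(OC)c1 | intermediate
23 | allyl (Z)-3-[3-(benzyloxy)-2-methoxy-5-(triisopropylsilyloxy)phenoxy]-3-[3-methoxy-4-(triisopropylsilyloxy)phenyl]prop-2-enoate | C=CCOC(=O)/C=C(\Oc1cc(O[Si](C(C)C)(C(C)C)C(C)C)cc(OCc2ccccc2)c1OC)c1ccc(O[Si](C(C)C)(C(C)C)C(C)C)c(OC)c1 | intermediate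
24 | (Z)-3-[3-(benzyloxy)-2-methoxy-5-(triisopropylsilyloxy)phenoxy]-3-[3-methoxy-4-(triisopropylsilyloxy)phenyl]prop-2-enoic acid | OC(=O)/C=C(\Oc1cc(O[Si](C(C)C)(C(C)C)C(C)C)cc(OCc2ccccc2)c1OC)c1ccc(O[Si](C(C)C)(C(C)C)C(C)C)c(OC)c1 | intermediate
25 | mixed anhydride of acid 24 with trifluoroacetic acid (not isolated) | FC(F)(F)C(=O)OC(=O)/C=C(\Oc1cc(O[Si](C(C)C)(C(C)C)C(C)C)cc(OCc2ccccc2)c1OC)c1ccc(O[Si](C(C)C)(C(C)C)C(C)C)c(OC)c1 | intermediate
26 | 7-(benzyloxy)-8-methoxy-2-[3-methoxy-4-(triisopropylsilyloxy)phenyl]-5-(triisopropylsilyloxy)-4H-chromen-4-one | COc1cc(-c2cc(=O)c3c(O[Si](C(C)C)(C(C)C)C(C)C)cc(OCc4ccccc4)c(OC)c3o2)ccc1O[Si](C(C)C)(C(C)C)C(C)C | intermediate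
27 | 2,3-epoxide of flavone 26 (racemic, not isolated) | COc1cc(C23OC2C(=O)c2c(O[Si](C(C)C)(C(C)C)C(C)C)cc(OCc4ccccc4)c(OC)c2O3)ccc1O[Si](C(C)C)(C(C)C)C(C)C | intermediate
28 | 7-(benzyloxy)-3-hydroxy-8-methoxy-2-[3-methoxy-4-(triisopropylsilyloxy)phenyl]-5-(triisopropylsilyloxy)-4H-chromen-4-one | COc1cc(-c2oc3c(OC)c(OCc4ccccc4)cc(O[Si](C(C)C)(C(C)C)C(C)C)c3c(=O)c2O)ccc1O[Si](C(C)C)(C(C)C)C(C)C | intermediate
29 | 7-(benzyloxy)-8-methoxy-2-[3-methoxy-4-(triisopropylsilyloxy)phenyl]-3,5-bis(triisopropylsilyloxy)-4H-chromen-4-one | COc1cc(-c2oc3c(OC)c(OCc4ccccc4)cc(O[Si](C(C)C)(C(C)C)C(C)C)c3c(=O)c2O[Si](C(C)C)(C(C)C)C(C)C)ccc1O[Si](C(C)C)(C(C)C)C(C)C | intermediate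
30 | 7-hydroxy-8-methoxy-2-[3-methoxy-4-(triisopropylsilyloxy)phenyl]-3,5-bis(triisopropylsilyloxy)-4H-chromen-4-one | COc1cc(-c2oc3c(OC)c(O)cc(O[Si](C(C)C)(C(C)C)C(C)C)c3c(=O)c2O[Si](C(C)C)(C(C)C)C(C)C)ccc1O[Si](C(C)C)(C(C)C)C(C)C | intermediate
31 | prenyl bromide (1-bromo-3-methylbut-2-ene) | CC(C)=CCBr | starting material
32 | 8-methoxy-2-[3-methoxy-4-(triisopropylsilyloxy)phenyl]-7-[(3-methylbut-2-en-1-yl)oxy]-3,5-bis(triisopropylsilyloxy)-4H-chromen-4-one | COc1cc(-c2oc3c(OC)c(OCC=C(C)C)cc(O[Si](C(C)C)(C(C)C)C(C)C)c3c(=O)c2O[Si](C(C)C)(C(C)C)C(C)C)ccc1O[Si](C(C)C)(C(C)C)C(C)C | intermediate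
33 | 3,5-dihydroxy-2-(4-hydroxy-3-methoxyphenyl)-8-methoxy-7-[(3-methylbut-2-en-1-yl)oxy]-4H-chromen-4-one | COc1cc(-c2oc3c(OC)c(OCC=C(C)C)cc(O)c3c(=O)c2O)ccc1O | target

**Step count and risks**

Total step count: 16. Longest linear sequence: 12 steps (1, 2, 3, 5, 9, 10, 11, 12, 13, 14, 15, 16).

Steps most likely to fail:

1. Step 5. The excited diazo enone may not enter the Wolff manifold cleanly, the vinylketene may oligomerise or acylate the phenol as it forms, and the benzyl ether may be cleaved photochemically. The fallback is the thermal benzannulation without light; it sets out from alkyne 12 and comes back at phenol 17. Benzyl alcohol and trichloroethylene (KH, THF) would give benzyl (E)-1,2-dichloroethenyl ether F1. n-BuLi (2 equiv, −78 °C) would convert it into lithium (benzyloxy)ethynide F2, quenched with methanol to benzyloxyethyne F3. Methoxyketene F4, released from methoxyacetyl chloride by Et3N at 0 °C, would add to F3 in a (2+2) cycloaddition to give 3-(benzyloxy)-4-methoxycyclobut-2-en-1-one F5. Heating F5 with 12 in toluene at 80 °C should open the four-membered ring thermally to the same vinylketene 13 and carry on through 14, 15 and 16 to 17.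

2. Step 4. Silylation may take place at carbon to give the silylketene, fragmentation of the lithioisoxazole may be incomplete, and the volatile, moisture-sensitive ynol ether may be lost during separation from benzonitrile. The fallback generates the ynolate by oxidation; it sets out from silyl chloride 9 and comes back at alkyne 12. Acetylene and n-BuLi in THF at −78 °C would give lithium acetylide F6, which lithium tert-butyl peroxide (from anhydrous t-BuOOH and LiN(SiMe3)2) should oxidise to ethynolate 11 free of benzonitrile; 9 then silylates oxygen to give 12.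

3. Step 9. Addition to the donor-substituted ynoate may be sluggish and call for temperatures at which carbonate or phenoxide begins to transfer or cleave the aryl silyl ethers. The fallback builds ring C from an ortho-formylated phenol; it sets out from phenol 17 (with acetylide 21 generated from dibromoalkene 20) and comes back at flavone 26.
   - Ortho-specific formylation of 17 (MgCl2, Et3N, paraformaldehyde, MeCN, reflux) should give 4-(benzyloxy)-2-hydroxy-3-methoxy-6-(triisopropylsilyloxy)benzaldehyde F7.
   - Addition of 21 (2.5 equiv, THF, −78 → 0 °C) would give 3-(benzyloxy)-6-{1-hydroxy-3-[3-methoxy-4-(triisopropylsilyloxy)phenyl]prop-2-yn-1-yl}-2-methoxy-5-(triisopropylsilyloxy)phenol F8.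
   - MnO2 in CH2Cl2 would oxidise it to 1-[4-(benzyloxy)-2-hydroxy-3-methoxy-6-(triisopropylsilyloxy)phenyl]-3-[3-methoxy-4-(triisopropylsilyloxy)phenyl]prop-2-yn-1-one F9.
   - 6-endo oxa-Michael cyclisation (DMAP, 10 mol %, DMF, rt) then closes ring C to 26.

**Further compounds**

F1 | step 5 | benzyl (E)-1,2-dichloroethenyl ether | Cl/C=C(/Cl)OCc1ccccc1
F2 | step 5 | lithium (benzyloxy)ethynide | [Li]C#COCc1ccccc1
F3 | step 5 | benzyloxyethyne | C#COCc1ccccc1
F4 | step 5 | methoxyketene | COC=C=O
F5 | step 5 | 3-(benzyloxy)-4-methoxycyclobut-2-en-1-one (racemic) | COC1C(=O)C=C1OCc1ccccc1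
F6 | step 4 | lithium acetylide | [Li]C#C
F7 | step 9 | 4-(benzyloxy)-2-hydroxy-3-methoxy-6-(triisopropylsilyloxy)benzaldehyde | O=Cc1c(O)c(OC)c(OCc2ccccc2)cc1O[Si](C(C)C)(C(C)C)C(C)C
F8 | step 9 | 3-(benzyloxy)-6-{1-hydroxy-3-[3-methoxy-4-(triisopropylsilyloxy)phenyl]prop-2-yn-1-yl}-2-methoxy-5-(triisopropylsilyloxy)phenol (racemic) | OC(C#Cc1ccc(O[Si](C(C)C)(C(C)C)C(C)C)c(OC)c1)c1c(O)c(OC)c(OCc2ccccc2)cc1O[Si](C(C)C)(C(C)C)C(C)C
F9 | step 9 | 1-[4-(benzyloxy)-2-hydroxy-3-methoxy-6-(triisopropylsilyloxy)phenyl]-3-[3-methoxy-4-(triisopropylsilyloxy)phenyl]prop-2-yn-1-one | O=C(C#Cc1ccc(O[Si](C(C)C)(C(C)C)C(C)C)c(OC)c1)c1c(O)c(OC)c(OCc2ccccc2)cc1O[Si](C(C)C)(C(C)C)C(C)C
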